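## Retrosynthetic overview

1. Target ⇐ final desilylation ⇐ C8–O acylation with (R)-2-methylbutanoic acid (from tiglic acid by asymmetric hydrogenation) ⇐ C14 allylic oxidation ⇐ α-methylenation of the macrocyclic lactone.
2. Ten-membered carbocycle (second and last ring) ⇐ ring-closing metathesis forming C1=C10.
3. C9–C10 ⇐ chelation-controlled addition of a 2-metallated allyl ether to a C9 aldehyde; C3–C4 ⇐ Negishi coupling on a (Z)-iodoalkene made by hydroxyl-directed hydroalumination of a propargylic alcohol.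
4. γ-Lactone (first ring) ⇐ oxidative cleavage of a C7 allyl group onto the C6 hydroxyl; C6 ⇐ asymmetric transfer hydrogenation of an ynone; C7 ⇐ Fráter–Seebach allylation.
5. C8 (first stereocenter) ⇐ ketoreductase reduction of achiral ethyl 4-[(4-methoxybenzyl)oxy]-3-oxobutanoate.

Assumption: atoms carry germacranolide numbers (ring C1–C10, lactone C11/C12 closed on O–C6, exocyclic CH2 = C13, CHO = C14, CH2OH = C15), and the SMILES is read as 6R,7S,8S,9S with an (R)-2-methylbutanoate and both ring double bonds ring-cis (C2 cis to C9, C3 cis to C6).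

## Route

Step 1
Reactants: 1 ethyl 4-chloro-3-oxobutanoate; 2 4-methoxybenzyl alcohol
Product: 3 ethyl 4-[(4-methoxybenzyl)oxy]-3-oxobutanoate
Conditions: NaH (2.2 equiv), THF, 0 °C → rt; then 1 M HCl
Reagents that add atoms: none
Why: Williamson etherification in which the second equivalent of NaH holds the β-keto ester as its enolate while the alkoxide of 2 displaces chloride; no stereocenter is formed.

Step 2
Reactants: 3 ethyl 4-[(4-methoxybenzyl)oxy]-3-oxobutanoate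
Product: 4 ethyl (3S)-3-hydroxy-4-[(4-methoxybenzyl)oxy]butanoate
Conditions: (S)-selective ketoreductase (NADPH-dependent alcohol dehydrogenase), NADP+ (cat.), i-PrOH (15 vol %), phosphate buffer pH 7.0, 30 °C
Reagents that add atoms: none
Why: Enzymatic asymmetric ketone reduction in which the ketoreductase delivers hydride from NADPH to one carbonyl face (expected >99% ee, i-PrOH recycling the cofactor), setting C8 as the first stereocenter.

Step 3
Reactants: 4 ethyl (3S)-3-hydroxy-4-[(4-methoxybenzyl)oxy]butanoate; 5 allyl bromide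
Product: 7 ethyl (2R,3S)-3-hydroxy-4-[(4-methoxybenzyl)oxy]-2-(prop-2-en-1-yl)butanoate, via dilithium dianion 6 (not isolated)
Conditions: LiN(i-Pr)2 (2.2 equiv), THF, −78 → −20 °C; 5, DMPU, −78 → −10 °C; NH4Cl (aq.)
Reagents that add atoms: none
Why: Fráter–Seebach alkylation in which the lithium-chelated alkoxide enolate is allylated on the face anti to the C9 substituent, giving the 2,3-anti product and thereby setting C7 from C8.

Step 4
Reactants: 7 ethyl (2R,3S)-3-hydroxy-4-[(4-methoxybenzyl)oxy]-2-(prop-2-en-1-yl)butanoate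
Product: 8 ethyl (2R)-2-[(4S)-2-(4-methoxyphenyl)-1,3-dioxolan-4-yl]pent-4-enoate (acetal epimers)
Conditions: DDQ (1.2 equiv), 4 Å molecular sieves, CH2Cl2, 0 °C
Reagents that add atoms: none
Why: Anhydrous DDQ oxidation of the PMB ether gives an oxocarbenium ion that the neighbouring C8 hydroxyl traps (oxidative acetalization), protecting the C8/C9 diol without touching the stereocenters.

Step 5
Reactants: 8 ethyl (2R)-2-[(4S)-2-(4-methoxyphenyl)-1,3-dioxolan-4-yl]pent-4-enoate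
Product: 9 (2R)-N-methoxy-2-[(4S)-2-(4-methoxyphenyl)-1,3-dioxolan-4-yl]-N-methylpent-4-enamide
Conditions: MeNH(OMe)·HCl (3 equiv), i-PrMgCl (6 equiv), THF, −20 → 0 °C
Reagents that add atoms: N,O-dimethylhydroxylamine hydrochloride, CNOC.Cl
Why: Weinreb amide formation by aminolysis of the ester with the magnesium amide at low temperature, conditions known to leave α-stereocenters such as C7 intact.

Step 6
Reactants: 9 (2R)-N-methoxy-2-[(4S)-2-(4-methoxyphenyl)-1,3-dioxolan-4-yl]-N-methylpent-4-enamide; 10 tert-butyl(dimethyl)(prop-2-yn-1-yloxy)silane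
Product: 12 (5R)-1-[(tert-butyldimethylsilyl)oxy]-5-[(4S)-2-(4-methoxyphenyl)-1,3-dioxolan-4-yl]oct-7-en-2-yn-4-one, via lithium acetylide 11 (not isolated)
Conditions: 10 (1.5 equiv), n-BuLi, THF, −78 °C; then 9, −78 → 0 °C; NH4Cl (aq.)
Reagents that add atoms: none
Why: Weinreb ketone synthesis in which the chelated tetrahedral intermediate stops after one acetylide addition, attaching C5, C4 and C15.

Step 7
Reactants: 12 (5R)-1-[(tert-butyldimethylsilyl)oxy]-5-[(4S)-2-(4-methoxyphenyl)-1,3-dioxolan-4-yl]oct-7-en-2-yn-4-one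
Product: 13 (4S,5S)-1-[(tert-butyldimethylsilyl)oxy]-5-[(4S)-2-(4-methoxyphenyl)-1,3-dioxolan-4-yl]oct-7-en-2-yn-4-ol
Conditions: Ru[(S,S)-TsDPEN](p-cymene) (2 mol %), i-PrOH, 25 °C
Reagents that add atoms: none
Why: Noyori asymmetric transfer hydrogenation of an ynone under base-free conditions, in which the (S,S)-catalyst (alkyne in the π-group position) sets the C6 carbinol by catalyst control without epimerising C7.

Step 8
Reactants: 13 (4S,5S)-1-[(tert-butyldimethylsilyl)oxy]-5-[(4S)-2-(4-methoxyphenyl)-1,3-dioxolan-4-yl]oct-7-en-2-yn-4-ol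
Product: 15 (2Z,4S,5S)-1-[(tert-butyldimethylsilyl)oxy]-2-iodo-5-[(4S)-2-(4-methoxyphenyl)-1,3-dioxolan-4-yl]octa-2,7-dien-4-ol, via cyclic vinylalanate 14 (not isolated)
Conditions: NaAlH2(OCH2CH2OMe)2 (Red-Al, 2.5 equiv), THF, 0 °C → rt; EtOAc; I2, −78 → 0 °C; KNaC4H4O6 (aq.), Na2S2O3 (aq.)
Reagents that add atoms: iodine, II
Why: Hydroxyl-directed trans-hydroalumination places hydride on C5 and aluminium on C4 cis to C6 in a five-membered alanate, and iodinolysis with retention gives the (Z)-iodoalkene that fixes the C4=C5 geometry.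

Step 9
Reactants: 15 (2Z,4S,5S)-1-[(tert-butyldimethylsilyl)oxy]-2-iodo-5-[(4S)-2-(4-methoxyphenyl)-1,3-dioxolan-4-yl]octa-2,7-dien-4-ol
Product: 16 (2Z,4S,5S)-1-[(tert-butyldimethylsilyl)oxy]-5-{(1S)-2-hydroxy-1-[(4-methoxybenzyl)oxy]ethyl}-2-iodoocta-2,7-dien-4-ol
Conditions: i-Bu2AlH (5 equiv), CH2Cl2, −78 → 0 °C; KNaC4H4O6 (aq.)
Reagents that add atoms: none
Why: Regioselective reductive opening of the 4-methoxybenzylidene acetal, in which the aluminium hydride binds the less hindered primary oxygen and cleaves that C–O bond, leaves the PMB ether on O8 and frees the C9 hydroxyl.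

Step 10
Reactants: 16 (2Z,4S,5S)-1-[(tert-butyldimethylsilyl)oxy]-5-{(1S)-2-hydroxy-1-[(4-methoxybenzyl)oxy]ethyl}-2-iodoocta-2,7-dien-4-ol
Product: 17 (2Z,4S,5S)-1-[(tert-butyldimethylsilyl)oxy]-2-iodo-5-{(1S)-1-[(4-methoxybenzyl)oxy]-2-[(triethylsilyl)oxy]ethyl}octa-2,7-dien-4-ol
Conditions: Et3SiCl (1.05 equiv), imidazole, CH2Cl2, −78 °C
Reagents that add atoms: chlorotriethylsilane, CC[Si](CC)(CC)Cl
Why: Selective silylation of the primary C9 hydroxyl over the hindered secondary allylic C6 hydroxyl, so that only O6 can later close the lactol.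

Step 11
Reactants: 17 (2Z,4S,5S)-1-[(tert-butyldimethylsilyl)oxy]-2-iodo-5-{(1S)-1-[(4-methoxybenzyl)oxy]-2-[(triethylsilyl)oxy]ethyl}octa-2,7-dien-4-ol
Product: 19 (4S,5S)-5-{(1Z)-3-[(tert-butyldimethylsilyl)oxy]-2-iodoprop-1-en-1-yl}-4-{(1S)-1-[(4-methoxybenzyl)oxy]-2-[(triethylsilyl)oxy]ethyl}oxolan-2-ol (anomers), via vicinal diol 18 (not isolated)
Conditions: K2OsO4·2H2O (2 mol %), NaIO4 (4 equiv), 2,6-lutidine, 1,4-dioxane/H2O 3:1, rt
Reagents that add atoms: sodium periodate, [Na+].[O-]I(=O)(=O)=O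
Why: Lemieux–Johnson cleavage of the terminal alkene (the iodoalkene is electron-poor and inert) gives the C12 aldehyde, which the C6 hydroxyl traps as a five-membered lactol.

Step 12
Reactants: 19 (4S,5S)-5-{(1Z)-3-[(tert-butyldimethylsilyl)oxy]-2-iodoprop-1-en-1-yl}-4-{(1S)-1-[(4-methoxybenzyl)oxy]-2-[(triethylsilyl)oxy]ethyl}oxolan-2-ol
Product: 20 (4S,5S)-5-{(1Z)-3-[(tert-butyldimethylsilyl)oxy]-2-iodoprop-1-en-1-yl}-4-{(1S)-1-[(4-methoxybenzyl)oxy]-2-[(triethylsilyl)oxy]ethyl}oxolan-2-one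
Conditions: TEMPO (20 mol %), PhI(OAc)2 (1.5 equiv), CH2Cl2, rt
Reagents that add atoms: none
Why: Oxoammonium oxidation of the lactol to the lactone closes the first ring as the 12,6-olide with the trans relationship already fixed by C6 and C7.

Step 13
Reactants: 20 (4S,5S)-5-{(1Z)-3-[(tert-butyldimethylsilyl)oxy]-2-iodoprop-1-en-1-yl}-4-{(1S)-1-[(4-methoxybenzyl)oxy]-2-[(triethylsilyl)oxy]ethyl}oxolan-2-one; 21 but-3-en-1-ylzinc bromide
Product: 22 (4S,5R)-5-[(1E)-2-{[(tert-butyldimethylsilyl)oxy]methyl}hexa-1,5-dien-1-yl]-4-{(1S)-1-[(4-methoxybenzyl)oxy]-2-[(triethylsilyl)oxy]ethyl}oxolan-2-one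
Conditions: 21 (3 equiv), Pd(dppf)Cl2·CH2Cl2 (5 mol %), THF, rt
Reagents that add atoms: none
Why: Negishi sp2–sp3 coupling with retention of alkene geometry installs C3–C1 cis to C6 (fast oxidative addition of the alkenyl iodide to zerovalent palladium, dppf suppressing β-hydride elimination), and the lactone tolerates the organozinc.

Step 14
Reactants: 22 (4S,5R)-5-[(1E)-2-{[(tert-butyldimethylsilyl)oxy]methyl}hexa-1,5-dien-1-yl]-4-{(1S)-1-[(4-methoxybenzyl)oxy]-2-[(triethylsilyl)oxy]ethyl}oxolan-2-one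
Product: 23 (4S,5R)-5-[(1E)-2-{[(tert-butyldimethylsilyl)oxy]methyl}hexa-1,5-dien-1-yl]-4-{(1S)-2-hydroxy-1-[(4-methoxybenzyl)oxy]ethyl}oxolan-2-one
Conditions: PPTS (0.2 equiv), MeOH/CH2Cl2 1:1, 0 °C
Reagents that add atoms: none
Why: Acid-catalysed methanolysis removes the primary triethylsilyl ether far faster than the tert-butyldimethylsilyl ether, freeing only the C9 hydroxyl.

Step 15
Reactants: 23 (4S,5R)-5-[(1E)-2-{[(tert-butyldimethylsilyl)oxy]methyl}hexa-1,5-dien-1-yl]-4-{(1S)-2-hydroxy-1-[(4-methoxybenzyl)oxy]ethyl}oxolan-2-one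
Product: 24 (2S)-2-{(2R,3S)-2-[(1E)-2-{[(tert-butyldimethylsilyl)oxy]methyl}hexa-1,5-dien-1-yl]-5-oxooxolan-3-yl}-2-[(4-methoxybenzyl)oxy]acetaldehyde
Conditions: Dess–Martin periodinane (1.5 equiv), NaHCO3, CH2Cl2, 0 °C → rt
Reagents that add atoms: none
Why: Buffered Dess–Martin oxidation gives the α-alkoxy aldehyde without epimerising C8; it is used crude at once.

Step 16
Reactants: 25 2,3-dibromoprop-1-ene; 2 4-methoxybenzyl alcohol
Product: 26 1-{[(2-bromoprop-2-en-1-yl)oxy]methyl}-4-methoxybenzene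
Conditions: NaH (1.1 equiv), THF, 0 °C → rt
Reagents that add atoms: none
Why: Williamson etherification at the allylic bromide; the vinylic bromide is inert to SN2 displacement.

Step 17
Reactants: 24 (2S)-2-{(2R,3S)-2-[(1E)-2-{[(tert-butyldimethylsilyl)oxy]methyl}hexa-1,5-dien-1-yl]-5-oxooxolan-3-yl}-2-[(4-methoxybenzyl)oxy]acetaldehyde; 26 1-{[(2-bromoprop-2-en-1-yl)oxy]methyl}-4-methoxybenzene
Product: 29 (4S,5R)-5-[(1E)-2-{[(tert-butyldimethylsilyl)oxy]methyl}hexa-1,5-dien-1-yl]-4-{(1S,2S)-2-hydroxy-1-[(4-methoxybenzyl)oxy]-3-{[(4-methoxybenzyl)oxy]methyl}but-3-en-1-yl}oxolan-2-one, via vinyllithium 27 (not isolated), via vinylmagnesium bromide 28 (not isolated)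
Conditions: 26 (3 equiv), t-BuLi (6 equiv), Et2O, −78 °C; MgBr2·OEt2, −78 °C; then 24 + MgBr2·OEt2 in CH2Cl2, −78 °C; NH4Cl (aq.)
Reagents that add atoms: none
Why: Cram-chelate addition in which magnesium bridges the aldehyde oxygen and the C8 PMB ether oxygen and the alkenylmagnesium attacks the face opposite the C7 substituent, giving the 8,9-syn alcohol (C9 S); the aldehyde reacts far faster than the lactone at −78 °C.

Step 18
Reactants: 29 (4S,5R)-5-[(1E)-2-{[(tert-butyldimethylsilyl)oxy]methyl}hexa-1,5-dien-1-yl]-4-{(1S,2S)-2-hydroxy-1-[(4-methoxybenzyl)oxy]-3-{[(4-methoxybenzyl)oxy]methyl}but-3-en-1-yl}oxolan-2-one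
Product: 30 (1(10)Z,4E,6R,7S,8S,9S)-15-[(tert-butyldimethylsilyl)oxy]-9-hydroxy-8,14-bis[(4-methoxybenzyl)oxy]-13-norgermacra-1(10),4-dien-12,6-olide
Conditions: second-generation Hoveyda–Grubbs catalyst RuCl2(H2IMes)(=CH-C6H4-2-O-i-Pr) (15 mol %), 1,4-benzoquinone (30 mol %), toluene (0.5 mM), 80 °C
Reagents that add atoms: none
Why: Ring-closing metathesis between the terminal C1 alkene and the 1,1-disubstituted C10 alkene (free allylic hydroxyl assisting) closes the ten-membered ring, where the ring-cis trisubstituted alkene is the expected, less strained isomer and the existing trisubstituted C4=C5 bond cannot give a small-ring by-product.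

Step 19
Reactants: 30 (1(10)Z,4E,6R,7S,8S,9S)-15-[(tert-butyldimethylsilyl)oxy]-9-hydroxy-8,14-bis[(4-methoxybenzyl)oxy]-13-norgermacra-1(10),4-dien-12,6-olide
Product: 31 (1(10)Z,4E,6R,7S,8S,9S)-9,15-bis[(tert-butyldimethylsilyl)oxy]-8,14-bis[(4-methoxybenzyl)oxy]-13-norgermacra-1(10),4-dien-12,6-olide
Conditions: t-BuMe2SiOTf (1.5 equiv), 2,6-lutidine, CH2Cl2, −78 → 0 °C
Reagents that add atoms: tert-butyldimethylsilyl trifluoromethanesulfonate, CC(C)(C)[Si](C)(C)OS(=O)(=O)C(F)(F)F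
Why: Silyl triflate silylation protects the hindered allylic C9 hydroxyl before the enolate and oxidation chemistry.

Step 20
Reactants: 31 (1(10)Z,4E,6R,7S,8S,9S)-9,15-bis[(tert-butyldimethylsilyl)oxy]-8,14-bis[(4-methoxybenzyl)oxy]-13-norgermacra-1(10),4-dien-12,6-olide
Product: 33 13-(dimethylamino)-9,15-bis[(tert-butyldimethylsilyl)oxy]-8,14-bis[(4-methoxybenzyl)oxy]germacra-1(10),4-dien-12,6-olide (C11 epimers), via lithium enolate 32 (not isolated)
Conditions: LiN(SiMe3)2 (1.5 equiv), THF, −78 °C; [Me2N=CH2]I (3 equiv), −78 °C → rt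
Reagents that add atoms: Eschenmoser's salt, C[N+](C)=C.[I-]
Why: Mannich reaction of the lactone lithium enolate with the iminium salt adds C13; the molecule has no other acidic site or β-leaving group, and the C11 configuration is irrelevant.

Step 21
Reactants: 33 13-(dimethylamino)-9,15-bis[(tert-butyldimethylsilyl)oxy]-8,14-bis[(4-methoxybenzyl)oxy]germacra-1(10),4-dien-12,6-olide
Product: 35 (1(10)Z,4E,6R,7S,8S,9S)-9,15-bis[(tert-butyldimethylsilyl)oxy]-8,14-bis[(4-methoxybenzyl)oxy]germacra-1(10),4,11(13)-trien-12,6-olide, via trimethylammonium iodide 34 (not isolated)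
Conditions: MeI (excess), CH2Cl2/MeOH, rt; then NaHCO3 (aq.), EtOAc, rt
Reagents that add atoms: none
Why: Quaternisation and mild-base E1cB (Hofmann-type) elimination of trimethylamine unveil the α-methylene lactone.

Step 22
Reactants: 35 (1(10)Z,4E,6R,7S,8S,9S)-9,15-bis[(tert-butyldimethylsilyl)oxy]-8,14-bis[(4-methoxybenzyl)oxy]germacra-1(10),4,11(13)-trien-12,6-olide
Product: 36 (1(10)Z,4E,6R,7R,8S,9S)-9,15-bis[(tert-butyldimethylsilyl)oxy]-8,14-dihydroxygermacra-1(10),4,11(13)-trien-12,6-olide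
Conditions: DDQ (3 equiv), CH2Cl2/pH 7 phosphate buffer 10:1, 0 °C → rt
Reagents that add atoms: none
Why: Oxidative cleavage of both PMB ethers frees O8 and O14 at once while the silyl ethers and the Michael acceptor are untouched (any C14 over-oxidation only anticipates the next step).

Step 23
Reactants: 36 (1(10)Z,4E,6R,7R,8S,9S)-9,15-bis[(tert-butyldimethylsilyl)oxy]-8,14-dihydroxygermacra-1(10),4,11(13)-trien-12,6-olide
Product: 37 (1(10)E,4E,6R,7R,8S,9S)-9,15-bis[(tert-butyldimethylsilyl)oxy]-8-hydroxy-14-oxogermacra-1(10),4,11(13)-trien-12,6-olide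
Conditions: MnO2 (20 equiv), CH2Cl2, rt
Reagents that add atoms: none
Why: MnO2 oxidises only the primary allylic C14 alcohol to the enal and leaves the saturated secondary C8 alcohol, which differentiates the two hydroxyls without protecting groups.

Step 24
Reactants: 38 tiglic acid
Product: 39 (2R)-2-methylbutanoic acid
Conditions: Ru(OAc)2[(R)-H8-BINAP] (0.5 mol %), H2 (1.5 atm), MeOH, 20 °C
Reagents that add atoms: none
Why: Carboxylate-directed asymmetric hydrogenation of the α,β-unsaturated acid, in which the (R)-configured ligand gives the (R)-acid (about 97% ee).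

Step 25
Reactants: 37 (1(10)E,4E,6R,7R,8S,9S)-9,15-bis[(tert-butyldimethylsilyl)oxy]-8-hydroxy-14-oxogermacra-1(10),4,11(13)-trien-12,6-olide; 39 (2R)-2-methylbutanoic acid
Product: 41 (1(10)E,4E,6R,7S,8S,9S)-9,15-bis[(tert-butyldimethylsilyl)oxy]-8-{[(2R)-2-methylbutanoyl]oxy}-14-oxogermacra-1(10),4,11(13)-trien-12,6-olide, via mixed anhydride 40 (not isolated)
Conditions: 39 (3 equiv), 2,4,6-trichlorobenzoyl chloride, Et3N, THF, rt; then 37, DMAP, toluene, rt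
Reagents that add atoms: none
Why: Yamaguchi esterification acylates the hindered C8 hydroxyl through the acylpyridinium derived from the mixed anhydride, without a ketene pathway, so the acid's α-stereocenter is kept.

Step 26
Reactants: 41 (1(10)E,4E,6R,7S,8S,9S)-9,15-bis[(tert-butyldimethylsilyl)oxy]-8-{[(2R)-2-methylbutanoyl]oxy}-14-oxogermacra-1(10),4,11(13)-trien-12,6-olide
Product: 42 (1(10)E,4E,6R,7S,8S,9S)-9,15-dihydroxy-8-{[(2R)-2-methylbutanoyl]oxy}-14-oxogermacra-1(10),4,11(13)-trien-12,6-olide (target)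
Conditions: HF·pyridine, pyridine, THF, 0 °C → rt
Reagents that add atoms: none
Why: Mildly acidic fluoride desilylation removes both silyl ethers without the 8→9 acyl migration or conjugate additions that basic conditions would cause.

## Compound list

1 | ethyl 4-chloro-3-oxobutanoate | CCOC(=O)CC(=O)CCl | starting material
2 | 4-methoxybenzyl alcohol | COc1ccc(CO)cc1 | starting material
3 | ethyl 4-[(4-methoxybenzyl)oxy]-3-oxobutanoate | CCOC(=O)CC(=O)COCc1ccc(OC)cc1 | intermediate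
4 | ethyl (3S)-3-hydroxy-4-[(4-methoxybenzyl)oxy]butanoate | COc1ccc(COC[C@@H](O)CC(=O)OCC)cc1 | intermediate
5 | allyl bromide (3-bromoprop-1-ene) | C=CCBr | starting material
6 | dilithium dianion of 4 (lithium alkoxide, lithium ester enolate) | COc1ccc(COC[C@@H](O[Li])C=C(O[Li])OCC)cc1 | intermediate
7 | ethyl (2R,3S)-3-hydroxy-4-[(4-methoxybenzyl)oxy]-2-(prop-2-en-1-yl)butanoate | COc1ccc(COC[C@@H](O)[C@@H](CC=C)C(=O)OCC)cc1 | intermediate
8 | ethyl (2R)-2-[(4S)-2-(4-methoxyphenyl)-1,3-dioxolan-4-yl]pent-4-enoate (both epimers at the acetal carbon) | COc1ccc(C2OC[C@@H](O2)[C@@H](CC=C)C(=O)OCC)cc1 | intermediate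
9 | (2R)-N-methoxy-2-[(4S)-2-(4-methoxyphenyl)-1,3-dioxolan-4-yl]-N-methylpent-4-enamide | COc1ccc(C2OC[C@@H](O2)[C@@H](CC=C)C(=O)N(C)OC)cc1 | intermediate
10 | tert-butyl(dimethyl)(prop-2-yn-1-yloxy)silane | C#CCO[Si](C)(C)C(C)(C)C | starting material
11 | lithium acetylide of 10 | [Li]C#CCO[Si](C)(C)C(C)(C)C | intermediate
12 | (5R)-1-[(tert-butyldimethylsilyl)oxy]-5-[(4S)-2-(4-methoxyphenyl)-1,3-dioxolan-4-yl]oct-7-en-2-yn-4-one | COc1ccc(C2OC[C@@H](O2)[C@@H](CC=C)C(=O)C#CCO[Si](C)(C)C(C)(C)C)cc1 | intermediate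
13 | (4S,5S)-1-[(tert-butyldimethylsilyl)oxy]-5-[(4S)-2-(4-methoxyphenyl)-1,3-dioxolan-4-yl]oct-7-en-2-yn-4-ol | COc1ccc(C2OC[C@@H](O2)[C@@H](CC=C)[C@H](O)C#CCO[Si](C)(C)C(C)(C)C)cc1 | intermediate
14 | cyclic vinylalanate from 13 (sodium salt; aluminium on C4, bound to O6) | [Na+].COCCO[Al-]1(OCCOC)O[C@@H]([C@H](CC=C)[C@H]2COC(c3ccc(OC)cc3)O2)C=C1CO[Si](C)(C)C(C)(C)C | intermediate
15 | (2Z,4S,5S)-1-[(tert-butyldimethylsilyl)oxy]-2-iodo-5-[(4S)-2-(4-methoxyphenyl)-1,3-dioxolan-4-yl]octa-2,7-dien-4-ol | COc1ccc(C2OC[C@@H](O2)[C@@H](CC=C)[C@H](O)/C=C(/CO[Si](C)(C)C(C)(C)C)I)cc1 | intermediate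
16 | (2Z,4S,5S)-1-[(tert-butyldimethylsilyl)oxy]-5-{(1S)-2-hydroxy-1-[(4-methoxybenzyl)oxy]ethyl}-2-iodoocta-2,7-dien-4-ol | OC[C@@H](OCc1ccc(OC)cc1)[C@@H](CC=C)[C@H](O)/C=C(/CO[Si](C)(C)C(C)(C)C)I | intermediate
17 | (2Z,4S,5S)-1-[(tert-butyldimethylsilyl)oxy]-2-iodo-5-{(1S)-1-[(4-methoxybenzyl)oxy]-2-[(triethylsilyl)oxy]ethyl}octa-2,7-dien-4-ol | CC[Si](CC)(CC)OC[C@@H](OCc1ccc(OC)cc1)[C@@H](CC=C)[C@H](O)/C=C(/CO[Si](C)(C)C(C)(C)C)I | intermediate
18 | vicinal diol from 17 (terminal alkene dihydroxylated; epimers at the new carbinol) | CC[Si](CC)(CC)OC[C@@H](OCc1ccc(OC)cc1)[C@@H](CC(O)CO)[C@H](O)/C=C(/CO[Si](C)(C)C(C)(C)C)I | intermediate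
19 | (4S,5S)-5-{(1Z)-3-[(tert-butyldimethylsilyl)oxy]-2-iodoprop-1-en-1-yl}-4-{(1S)-1-[(4-methoxybenzyl)oxy]-2-[(triethylsilyl)oxy]ethyl}oxolan-2-ol (anomers) | CC[Si](CC)(CC)OC[C@@H](OCc1ccc(OC)cc1)[C@H]1CC(O)O[C@@H]1/C=C(/CO[Si](C)(C)C(C)(C)C)I | intermediate
20 | (4S,5S)-5-{(1Z)-3-[(tert-butyldimethylsilyl)oxy]-2-iodoprop-1-en-1-yl}-4-{(1S)-1-[(4-methoxybenzyl)oxy]-2-[(triethylsilyl)oxy]ethyl}oxolan-2-one | CC[Si](CC)(CC)OC[C@@H](OCc1ccc(OC)cc1)[C@H]1CC(=O)O[C@@H]1/C=C(/CO[Si](C)(C)C(C)(C)C)I | intermediate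
21 | but-3-en-1-ylzinc bromide (0.5 M in THF) | C=CCC[Zn]Br | starting material
22 | (4S,5R)-5-[(1E)-2-{[(tert-butyldimethylsilyl)oxy]methyl}hexa-1,5-dien-1-yl]-4-{(1S)-1-[(4-methoxybenzyl)oxy]-2-[(triethylsilyl)oxy]ethyl}oxolan-2-one | CC[Si](CC)(CC)OC[C@@H](OCc1ccc(OC)cc1)[C@H]1CC(=O)O[C@@H]1/C=C(/CO[Si](C)(C)C(C)(C)C)CCC=C | intermediate
23 | (4S,5R)-5-[(1E)-2-{[(tert-butyldimethylsilyl)oxy]methyl}hexa-1,5-dien-1-yl]-4-{(1S)-2-hydroxy-1-[(4-methoxybenzyl)oxy]ethyl}oxolan-2-one | OC[C@@H](OCc1ccc(OC)cc1)[C@H]1CC(=O)O[C@@H]1/C=C(/CO[Si](C)(C)C(C)(C)C)CCC=C | intermediate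
24 | (2S)-2-{(2R,3S)-2-[(1E)-2-{[(tert-butyldimethylsilyl)oxy]methyl}hexa-1,5-dien-1-yl]-5-oxooxolan-3-yl}-2-[(4-methoxybenzyl)oxy]acetaldehyde | O=C[C@@H](OCc1ccc(OC)cc1)[C@H]1CC(=O)O[C@@H]1/C=C(/CO[Si](C)(C)C(C)(C)C)CCC=C | intermediate
25 | 2,3-dibromoprop-1-ene | C=C(Br)CBr | starting material
26 | 1-{[(2-bromoprop-2-en-1-yl)oxy]methyl}-4-methoxybenzene | C=C(Br)COCc1ccc(OC)cc1 | intermediate
27 | vinyllithium from 26 (2-lithioallyl PMB ether) | [Li]C(=C)COCc1ccc(OC)cc1 | intermediate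
28 | vinylmagnesium bromide from 27 | Br[Mg]C(=C)COCc1ccc(OC)cc1 | intermediate
29 | (4S,5R)-5-[(1E)-2-{[(tert-butyldimethylsilyl)oxy]methyl}hexa-1,5-dien-1-yl]-4-{(1S,2S)-2-hydroxy-1-[(4-methoxybenzyl)oxy]-3-{[(4-methoxybenzyl)oxy]methyl}but-3-en-1-yl}oxolan-2-one | C=C(COCc1ccc(OC)cc1)[C@H](O)[C@@H](OCc1ccc(OC)cc1)[C@H]1CC(=O)O[C@@H]1/C=C(/CO[Si](C)(C)C(C)(C)C)CCC=C | intermediate
30 | (1(10)Z,4E,6R,7S,8S,9S)-15-[(tert-butyldimethylsilyl)oxy]-9-hydroxy-8,14-bis[(4-methoxybenzyl)oxy]-13-norgermacra-1(10),4-dien-12,6-olide (both ring alkenes ring-cis) | C1C(=O)O[C@@H]2/C=C(/CO[Si](C)(C)C(C)(C)C)CC/C=C(/COCc3ccc(OC)cc3)[C@H](O)[C@@H](OCc3ccc(OC)cc3)[C@@H]12 | intermediate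
31 | (1(10)Z,4E,6R,7S,8S,9S)-9,15-bis[(tert-butyldimethylsilyl)oxy]-8,14-bis[(4-methoxybenzyl)oxy]-13-norgermacra-1(10),4-dien-12,6-olide | C1C(=O)O[C@@H]2/C=C(/CO[Si](C)(C)C(C)(C)C)CC/C=C(/COCc3ccc(OC)cc3)[C@H](O[Si](C)(C)C(C)(C)C)[C@@H](OCc3ccc(OC)cc3)[C@@H]12 | intermediate
32 | lithium enolate of 31 | C1=C(O[Li])O[C@@H]2/C=C(/CO[Si](C)(C)C(C)(C)C)CC/C=C(/COCc3ccc(OC)cc3)[C@H](O[Si](C)(C)C(C)(C)C)[C@@H](OCc3ccc(OC)cc3)[C@@H]12 | intermediate
33 | 13-(dimethylamino)-9,15-bis[(tert-butyldimethylsilyl)oxy]-8,14-bis[(4-methoxybenzyl)oxy]germacra-1(10),4-dien-12,6-olide (6R,7S,8S,9S; C11 epimers) | CN(C)CC1C(=O)O[C@@H]2/C=C(/CO[Si](C)(C)C(C)(C)C)CC/C=C(/COCc3ccc(OC)cc3)[C@H](O[Si](C)(C)C(C)(C)C)[C@@H](OCc3ccc(OC)cc3)[C@@H]12 | intermediate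
34 | trimethylammonium iodide of 33 | C[N+](C)(C)CC1C(=O)O[C@@H]2/C=C(/CO[Si](C)(C)C(C)(C)C)CC/C=C(/COCc3ccc(OC)cc3)[C@H](O[Si](C)(C)C(C)(C)C)[C@@H](OCc3ccc(OC)cc3)[C@@H]12.[I-] | intermediate
35 | (1(10)Z,4E,6R,7S,8S,9S)-9,15-bis[(tert-butyldimethylsilyl)oxy]-8,14-bis[(4-methoxybenzyl)oxy]germacra-1(10),4,11(13)-trien-12,6-olide | C=C1C(=O)O[C@@H]2/C=C(/CO[Si](C)(C)C(C)(C)C)CC/C=C(/COCc3ccc(OC)cc3)[C@H](O[Si](C)(C)C(C)(C)C)[C@@H](OCc3ccc(OC)cc3)[C@@H]12 | intermediate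
36 | (1(10)Z,4E,6R,7R,8S,9S)-9,15-bis[(tert-butyldimethylsilyl)oxy]-8,14-dihydroxygermacra-1(10),4,11(13)-trien-12,6-olide | C=C1C(=O)O[C@@H]2/C=C(/CO[Si](C)(C)C(C)(C)C)CC/C=C(/CO)[C@H](O[Si](C)(C)C(C)(C)C)[C@@H](O)[C@@H]12 | intermediate
37 | (1(10)E,4E,6R,7R,8S,9S)-9,15-bis[(tert-butyldimethylsilyl)oxy]-8-hydroxy-14-oxogermacra-1(10),4,11(13)-trien-12,6-olide | C=C1C(=O)O[C@@H]2/C=C(/CO[Si](C)(C)C(C)(C)C)CC/C=C(/C=O)[C@H](O[Si](C)(C)C(C)(C)C)[C@@H](O)[C@@H]12 | intermediate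
38 | tiglic acid ((2E)-2-methylbut-2-enoic acid) | C/C=C(\C)C(=O)O | starting material
39 | (2R)-2-methylbutanoic acid | CC[C@@H](C)C(=O)O | intermediate
40 | mixed anhydride of 39 with 2,4,6-trichlorobenzoic acid | CC[C@@H](C)C(=O)OC(=O)c1c(Cl)cc(Cl)cc1Cl | intermediate
41 | (1(10)E,4E,6R,7S,8S,9S)-9,15-bis[(tert-butyldimethylsilyl)oxy]-8-{[(2R)-2-methylbutanoyl]oxy}-14-oxogermacra-1(10),4,11(13)-trien-12,6-olide | C=C1C(=O)O[C@@H]2/C=C(/CO[Si](C)(C)C(C)(C)C)CC/C=C(/C=O)[C@H](O[Si](C)(C)C(C)(C)C)[C@@H](OC(=O)[C@H](C)CC)[C@@H]12 | intermediate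
42 | (1(10)E,4E,6R,7S,8S,9S)-9,15-dihydroxy-8-{[(2R)-2-methylbutanoyl]oxy}-14-oxogermacra-1(10),4,11(13)-trien-12,6-olide (CNP0331447.8) | C=C1C(=O)O[C@@H]2/C=C(/CO)CC/C=C(/C=O)[C@H](O)[C@@H](OC(=O)[C@H](C)CC)[C@@H]12 | target

## Step count and risk

Total step count: 26. Longest linear sequence: 24 steps (steps 1–15, 17–23, 25 and 26; steps 16 and 24 are side branches).

Three steps most likely to fail:

Step 18 is the riskiest: the metathesis must engage a hindered 1,1-disubstituted alkene and close a ten-membered ring, so oligomers or no turnover are possible. The fallback closes the ring at C9–C10 by an intramolecular Nozaki–Hiyama–Kishi reaction instead. It sets out from 22. Cross-metathesis of the terminal alkene with crotonaldehyde (the same ruthenium catalyst, CH2Cl2, 40 °C) gives the (E)-enal F1. I2/pyridine in CH2Cl2 gives the (Z)-2-iodoenal F2, with iodine cis to C2. NaBH4/CeCl3·7H2O in MeOH at −40 °C gives the iodo allylic alcohol F3, and 4-methoxybenzyl trichloroacetimidate with La(OTf)3 (cat.) gives the PMB ether F4. PPTS/MeOH removes the triethylsilyl group to give the primary alcohol F5, and Dess–Martin periodinane gives the iodo aldehyde F6. CrCl2 (excess) with NiCl2 (cat.) in degassed DMSO at 1 mM then joins C10 to C9 with retention of the iodoalkene geometry and comes back to the route at 30; a C9 epimer, if formed, would be removed by chromatography.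

Step 17 can fail in generating the 2-lithioallyl ether (loss of alkoxide to give allene) or in the level of chelation control. The fallback sets C9 by catalyst-controlled ketone reduction instead. It sets out from 24. Coupling with bromide 26 under Nozaki–Hiyama–Kishi conditions (CrCl2, NiCl2 cat., DMF, rt) needs no organolithium and gives 29 together with its C9 epimer F7. Dess–Martin oxidation of the mixture gives the enone F8. Reduction with (S)-2-methyl-CBS-oxazaborolidine and BH3·SMe2 (THF, −30 °C), with the 2-substituted alkenyl group acting as the larger ketone substituent, is predicted to deliver the (9S)-alcohol and comes back to the route at 29.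

Step 20 can fail by incomplete aminomethylation or retro-Mannich loss on the hindered macrocyclic lactone enolate. The fallback is the selenoxide route, which replaces steps 20 and 21. It sets out from 31. LiN(SiMe3)2 then PhSeCl (THF, −78 °C) gives the 11-(phenylselanyl) lactone F9. LiN(SiMe3)2 then MeI gives the 11-methyl-11-(phenylselanyl) lactone F10; the methyl group enters anti to the C7 side chain, which leaves selenium anti to H-7. H2O2/pyridine (CH2Cl2, 0 °C) forms the selenoxide, whose syn-elimination can then take only a methyl hydrogen, and the sequence comes back to the route at 35.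

## Further compounds

F1 | step 18 | (E)-enal from cross-metathesis of 22 (C1=C10–C14HO; 8-O-PMB, 9-O-triethylsilyl, 15-O-TBS seco lactone) | CC[Si](CC)(CC)OC[C@@H](OCc1ccc(OC)cc1)[C@H]1CC(=O)O[C@@H]1/C=C(/CO[Si](C)(C)C(C)(C)C)CC/C=C/C=O
F2 | step 18 | (Z)-2-iodoenal from F1 (iodine on C10) | CC[Si](CC)(CC)OC[C@@H](OCc1ccc(OC)cc1)[C@H]1CC(=O)O[C@@H]1/C=C(/CO[Si](C)(C)C(C)(C)C)CC/C=C(/C=O)I
F3 | step 18 | (Z)-2-iodo allylic alcohol from F2 (C14–OH) | CC[Si](CC)(CC)OC[C@@H](OCc1ccc(OC)cc1)[C@H]1CC(=O)O[C@@H]1/C=C(/CO[Si](C)(C)C(C)(C)C)CC/C=C(/CO)I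
F4 | step 18 | PMB ether of F3 | CC[Si](CC)(CC)OC[C@@H](OCc1ccc(OC)cc1)[C@H]1CC(=O)O[C@@H]1/C=C(/CO[Si](C)(C)C(C)(C)C)CC/C=C(/COCc2ccc(OC)cc2)I
F5 | step 18 | primary C9 alcohol from F4 | OC[C@@H](OCc1ccc(OC)cc1)[C@H]1CC(=O)O[C@@H]1/C=C(/CO[Si](C)(C)C(C)(C)C)CC/C=C(/COCc2ccc(OC)cc2)I
F6 | step 18 | iodo aldehyde (C9 aldehyde, C10 iodide) | O=C[C@@H](OCc1ccc(OC)cc1)[C@H]1CC(=O)O[C@@H]1/C=C(/CO[Si](C)(C)C(C)(C)C)CC/C=C(/COCc2ccc(OC)cc2)I
F7 | step 17 | C9 epimer of 29 ((1S,2R)-configured side chain) | C=C(COCc1ccc(OC)cc1)[C@@H](O)[C@@H](OCc1ccc(OC)cc1)[C@H]1CC(=O)O[C@@H]1/C=C(/CO[Si](C)(C)C(C)(C)C)CCC=C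
F8 | step 17 | enone (C9 ketone) from 29 and F7 | C=C(COCc1ccc(OC)cc1)C(=O)[C@@H](OCc1ccc(OC)cc1)[C@H]1CC(=O)O[C@@H]1/C=C(/CO[Si](C)(C)C(C)(C)C)CCC=C
F9 | step 20 | 11-(phenylselanyl) derivative of 31 | C1([Se]c4ccccc4)C(=O)O[C@@H]2/C=C(/CO[Si](C)(C)C(C)(C)C)CC/C=C(/COCc3ccc(OC)cc3)[C@H](O[Si](C)(C)C(C)(C)C)[C@@H](OCc3ccc(OC)cc3)[C@@H]12
F10 | step 20 | 11-methyl-11-(phenylselanyl) derivative of 31 | CC1([Se]c4ccccc4)C(=O)O[C@@H]2/C=C(/CO[Si](C)(C)C(C)(C)C)CC/C=C(/COCc3ccc(OC)cc3)[C@H](O[Si](C)(C)C(C)(C)C)[C@@H](OCc3ccc(OC)cc3)[C@@H]12
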